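The data are calculated from invented constants, and the scatter is random.

The time asked of dawn and winter, 4.0 min, lay past the last readings of gamma and eta at 3.00 min, so I needed a clock for the substrate that could be carried beyond them.

all flasks: substrate 0.050 M

| charge | partner | second reagent | third reagent | remark | time |
|---|---|---|---|---|---|
| gamma | 0.95 equiv | 0.90 equiv | 1.6 equiv | run made earlier |  |
| eta | 0.95 equiv | 0.90 equiv | 2 equiv | run made earlier |  |
| dawn | 0.950 equiv | 0.900 equiv | 1.70 equiv |  | 4.0 min |
| winter | 0.950 equiv | 0.900 equiv | 1.10 equiv |  | 4.0 min |

| run | time / min | substrate / % | product / % | intermediate B / % | intermediate A / % |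
|---|---|---|---|---|---|
| gamma | 0.417 | 87.7 | 0.1 | 1.4 | 11.0 |
| gamma | 0.833 | 78.0 | 0.7 | 4.1 | 17.2 |
| gamma | 1.33 | 68.7 | 2.0 | 8.9 | 20.0 |
| gamma | 1.50 | 66.8 | 3.0 | 9.5 | 20.8 |
| gamma | 2.00 | 60.0 | 6.1 | 13.0 | 21.5 |
| gamma | 2.50 | 54.3 | 8.3 | 14.8 | 21.5 |
| gamma | 3.00 | 50.1 | 12.4 | 16.4 | 20.8 |
| eta | 0.167 | 94.2 | 0 | 0.1 | 5.1 |
| eta | 0.417 | 87.4 | 0.2 | 1.4 | 10.7 |
| eta | 0.833 | 78.4 | 0.7 | 4.4 | 16.5 |
| eta | 1.33 | 68.7 | 2.9 | 8.1 | 20.1 |
| eta | 1.50 | 66.5 | 3.5 | 8.8 | 20.9 |
| eta | 2.00 | 60.1 | 6.8 | 12.2 | 21.5 |
| eta | 3.00 | 49.9 | 14.0 | 14.7 | 20.9 |

(readings scatter by 0.3 percentage points)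

- which of these there is most of at the end, counted by the substrate in it, dawn (intermediate B / product / substrate / intermediate A)
- which of these there is most of at the end, counted by the substrate in it, winter (intermediate B / product / substrate / intermediate A)
- the largest of these amounts at the end, in percent of the substrate charged, dawn
- the largest of these amounts at the end, in percent of the substrate charged, winter



At the last reading gamma held 50.1% substrate and eta 49.9%, a gap of 0.2 percentage points against a scatter of 0.3 points, with third reagent at 1.6 equiv and 2 equiv; I assumed that third reagent left the substrate curve unmoved in dawn too, and in winter, whose charge of 1.10 equiv is lower than either. Partner was charged at 0.95 equiv, so [partner] stayed close to [substrate], and I took the rate as second order in that one concentration. The reciprocal of the fraction left then climbs evenly, and gamma gave τ = 3.01 min, the time in which that reciprocal climbs by one. As a test, gamma at 1.50 min read 66.8%; this curve gives 66.7%, and first order through the same last point gives 70.8%.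

Two times carried the question, τ and 4.0 min. On this curve their ratio is substrate left over substrate reacted, so I reckoned 43.0% left in both flasks, and a rival needed 75.3% of the reacted substrate to pass it. In gamma at its last reading intermediate A, the largest of the three, held 41.7% of the reacted substrate, less than that, and on that margin, read before the asked time, I committed to substrate in both flasks.

The forecast named substrate for dawn and substrate for winter, at 43.2% and 43.2%, between 41.8% and 44.6%, and said: “This assumes the trend holds for one further minute.”

Dawn and winter ended with substrate most abundant, at 43.1% and 43.1%.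

    third reagent + intermediate B → product (k = 5.88 M⁻¹ min⁻¹)
    substrate + partner → intermediate A (k = 7.19 M⁻¹ min⁻¹)
    second reagent + intermediate A → intermediate B (k = 14.5 M⁻¹ min⁻¹)

Winter's largest rival, intermediate B at 21.9%, held 38.5% of the reacted substrate, short of the 75.3% I had reckoned. The order changed in a neighbour of winter with 1.60 equiv of partner, where substrate stood at 21.5% and intermediate A held most. Another neighbour of winter had 0.013 M substrate with the equivalents held; taking τ in inverse proportion to the charge, I reckoned 11.6 min and 74.3% left, and that flask held 74.0%.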